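(The earlier runs and the new flask are simulated with made-up constants, noise included.)

The easy step was the clock: in the beta flask, where starting material is dosed steadily into the reagent, the first drop had 4.0 min to react before work-up and the last had 0.800 min.

| flask | starting material | reagent | remark | time |
|---|---|---|---|---|
| noon | 0.051 M | 0.0612 M | run made earlier |  |
| midnight | 0.034 M | 0.0612 M | run made earlier |  |
| dawn | 0.076 M | 0.0612 M | run made earlier |  |
| winter | 0.051 M | 0.031 M | run made earlier |  |
| gamma | 0.051 M | 0.0612 M | everything together in a closed stirred flask, run for 4.0 min | 4.0 min |
| beta | 0.051 M (fed, over 3.20 min) | 0.0612 M | a stirred flask in which starting material is dosed at a steady rate over 3.20 min without added volume, worked up at 4.0 min | 4.0 min |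
| epsilon | 0.051 M | 0.0612 M | one stirred flow tank at steady state, fed with the mixture as stated, mean residence time 4.0 min |  |
| eta | 0.051 M | 0.0612 M | one stirred flow tank at steady state, fed with the mixture as stated, mean residence time 40.0 min |  |

| run | time / min | target / % |
|---|---|---|
| noon | 0.200 | 2.9 |
| noon | 0.333 | 4.2 |
| noon | 0.667 | 6.9 |
| noon | 1.33 | 13.0 |
| noon | 2.50 | 17.7 |
| midnight | 0.500 | 7.0 |
| midnight | 1.00 | 10.4 |
| midnight | 1.33 | 11.6 |
| midnight | 2.00 | 15.8 |
| midnight | 2.50 | 17.3 |
| dawn | 0.500 | 5.5 |
| dawn | 1.00 | 10.3 |
| dawn | 1.33 | 14.0 |
| dawn | 2.00 | 18.2 |
| dawn | 2.50 | 18.1 |
| winter | 0.200 | 3.6 |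
| winter | 0.667 | 8.1 |
| winter | 1.00 | 10.6 |
| winter | 1.50 | 15.6 |
| winter | 2.50 | 23.2 |

(each reading ± 1 percentage point)

- order of the set-ups by the amount of target at the outlet or at the end, in percent of the starting material put in, highest first (gamma / beta / epsilon / eta)
- amount of target at the outlet or at the end, in percent of the starting material put in, gamma
- amount of target at the outlet or at the end, in percent of the starting material put in, beta
- amount of target at the outlet or at the end, in percent of the starting material put in, epsilon
- amount of target at the outlet or at the end, in percent of the starting material put in, eta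

- the stated concentrations are those of everything mixed, before any reaction; amounts are the same in each set-up
- the feed brings no volume worth counting
- the earlier runs were made in a closed, stirred flask

Their average is 2.40 min, and I called it the mean age of the feed: the time an average mole of starting material spent in the flask. Could slices of different age simply be added? At 2.50 min the midnight, noon and dawn runs read 17.3%, 17.7% and 18.1%, a spread of 0.8 percentage points, less than the scatter of a reading, so at this reagent charge the percentages read at that time did not follow the amount of starting material. The winter run, with less reagent, read 23.2%, more than the noon run, so I used the noon curve, which has beta's charges.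

I kept the books on starting material, the limiting reagent by charge, at 0.051 M against 0.0612 M of reagent. Weighting the ages by Simpson's rule, of every 6 moles fed I entered 1 at the youngest age, worth 8.12% as target. I entered 4 at the mean age, worth 17.3%. The last 1 I entered at the oldest age, 4.0 min, worth 23.7%, with the last noon slope run on past the readings. The books closed at 16.8%. The single reading at the mean age differed from that by 0.46 points, inside the scatter of 1 point, so I took 17.3% as my own figure for beta, which is not the forecast's number.

The forecast ran gamma > beta > epsilon > eta, with 22% for gamma, 18% for beta, more than my 17.3%, 16% for epsilon and 12.5% for eta, on the ground that “the reagent doesn't drive formation; it destroys the target”.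

The flasks ranked eta > gamma > epsilon > beta: eta 58.0%, gamma 25.0%, epsilon 21.9%, beta 17.2%.

    starting material → target (k = 0.00240 s⁻¹)
    starting material → intermediate A (k = 6.90 × 10⁻⁴ s⁻¹)
    starting material + reagent ⇌ intermediate B (K = 31.0 M⁻¹, k = 0.240 M⁻¹ s⁻¹)
    intermediate A → intermediate C (k = 0.00920 s⁻¹)
    intermediate A → side product (k = 0.0110 s⁻¹)
    reagent + intermediate C ⇌ intermediate D (K = 56.0 M⁻¹, k = 0.0150 M⁻¹ s⁻¹)
    2 starting material → self-condensation product (k = 2.20 × 10⁻⁴ M⁻¹ s⁻¹)

At 4.00 min the beta flask held 41.5% of its starting material as intermediate B, more than the 17.2% it held as target. The neighbour of beta charged with 0.087 M of starting material has the same mean age, 2.40 min, so the noon curve again reads 17.3%, and that neighbour ended at 18.2% of target.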